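**Retrosynthetic overview**
- The flavonol pyranone ring is formed last, by Algar–Flynn–Oyamada oxidation of a chalcone made from a dihydrobenzofuran-4-carbaldehyde and a dibenzylated phloroacetophenone; hydrogenolysis of five benzyl ethers then gives the target.
- Key disconnection: the C3a–C3 bond of the dihydrofuran ring. The enabling feature is that C3 carries both the arene carbon C3a and the exocyclic CH2OH carbon, while C7a–O1–C2 is an intact aryl benzyl ether. This C3a–C3–C(exo) 1,2-relationship is the imprint of a 1,2-aryl shift: returning C3a to the exocyclic carbon unfolds the five-membered ring into the six-membered pyranone ring O1–C2–C3–C4(=O)–C4a–C8a of a flavanone. An oxidative ring contraction therefore makes the bond, sets C3 trans to C2 and delivers the CH2OH carbon as an ester.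
- The flavanone has a single centre, C2, set by ligand-controlled conjugate arylation of a chromone. The chromone comes from 1,2-bis(benzyloxy)-4-bromobenzene by ortho-lithiation/acetylation, chelation-controlled mono-debenzylation and enaminone cyclisation; the bromine is kept as the future aldehyde carbon.
- Order of ring formation: pyranone ring of the chromone/flavanone → contracted to the dihydrofuran ring → pyranone ring of the flavonol.

Key step: step 5

Assumption: the sense of induction of (S)-t-BuPyOx on chromone 6 is taken to be the one known for cyclic enones (aryl delivered to give the 2R product); if it proves opposite, the antipodal ligand is used with no other change.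

**Step 1**
Reactants: 1 1,2-bis(benzyloxy)-4-bromobenzene
Product: 3 1-[2,3-bis(benzyloxy)-6-bromophenyl]ethan-1-one, via aryllithium 2 (not isolated)
Conditions: LiN(i-Pr)2 (commercial solution, 1.1 equiv), THF, −78 °C; MeC(O)N(OMe)Me, −78 → 0 °C; aq. NH4Cl
Reagents that add atoms: N-methoxy-N-methylacetamide, CC(=O)N(C)OC
Why: The ring proton flanked by bromine and a benzyloxy group is the most acidic, so directed ortho-metalation should occur there at −78 °C (below the onset of aryne formation), and the aryllithium is acylated by the Weinreb amide, whose chelated adduct prevents over-addition.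

**Step 2**
Reactants: 3 1-[2,3-bis(benzyloxy)-6-bromophenyl]ethan-1-one
Product: 4 1-[3-(benzyloxy)-6-bromo-2-hydroxyphenyl]ethan-1-one
Conditions: BCl3 (1.1 equiv), CH2Cl2, −78 → −20 °C; H2O
Reagents that add atoms: none
Why: BCl3 chelates between the ketone oxygen and the ortho benzyloxy oxygen, so only that benzyl group should be cleaved (chelation-controlled ortho-selective O-debenzylation), leaving the remote benzyl ether and the aryl bromide.

**Step 3**
Reactants: 4 1-[3-(benzyloxy)-6-bromo-2-hydroxyphenyl]ethan-1-one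
Product: 6 8-(benzyloxy)-5-bromo-4H-chromen-4-one, via enaminone 5 (not isolated)
Conditions: Me2NCH(OMe)2, toluene, 100 °C; then conc. HCl, CH2Cl2, rt
Reagents that add atoms: N,N-dimethylformamide dimethyl acetal, COC(OC)N(C)C
Why: Condensation of the methyl ketone with the formamide acetal gives the enaminone, which under acid should cyclise by conjugate addition of the phenol and loss of dimethylamine (enaminone route to chromones).

**Step 4**
Reactants: 6 8-(benzyloxy)-5-bromo-4H-chromen-4-one; 7 [4-(benzyloxy)-3-methoxyphenyl]boronic acid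
Product: 8 (2R)-8-(benzyloxy)-2-[4-(benzyloxy)-3-methoxyphenyl]-5-bromo-2,3-dihydro-4H-chromen-4-one
Conditions: Pd(OCOCF3)2 (5 mol%), (S)-4-tert-butyl-2-(pyridin-2-yl)-4,5-dihydro-1,3-oxazole [(S)-t-BuPyOx, 6 mol%], NH4PF6 (30 mol%), H2O (5 equiv), ClCH2CH2Cl, 60 °C
Reagents that add atoms: none
Why: Catalytic asymmetric conjugate addition of an arylboronic acid to a chromone: cationic divalent palladium bearing the pyridine–oxazoline ligand transfers the aryl group to one enantioface of C2 (ligand control sets the R centre) and the palladium enolate is protonated; the aryl bromide should be inert because no zerovalent palladium is involved.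

**Step 5**
Reactants: 8 (2R)-8-(benzyloxy)-2-[4-(benzyloxy)-3-methoxyphenyl]-5-bromo-2,3-dihydro-4H-chromen-4-one
Product: 12 methyl (2R,3R)-7-(benzyloxy)-2-[4-(benzyloxy)-3-methoxyphenyl]-4-bromo-2,3-dihydro-1-benzofuran-3-carboxylate, via dimethyl ketal 9 (not isolated), via enol ether 10 (not isolated), via iodanyl ketal 11 (not isolated)
Conditions: PhI(OAc)2 (1.2 equiv), conc. H2SO4 (2 equiv), HC(OMe)3, 0 °C → rt; then H2O
Reagents that add atoms: trimethyl orthoformate, COC(OC)OC; water, O
Why: Acid-catalysed ketalisation of the C4 carbonyl (9) and loss of methanol give enol ether 10, whose C3 attacks electrophilic trivalent iodine anti to the C2 aryl group to give the trans iodanyl ketal 11; departure of iodobenzene is then assisted by a 1,2-shift of the ring-fusion carbon C4a from C4 to C3, pushed by the two ketal oxygens, and the resulting dimethoxycarbenium ion is hydrolysed to the methyl ester on work-up. The closest known reaction type is the hypervalent-iodine (or trivalent thallium) oxidative ring contraction of flavanones to methyl trans-2-aryl-2,3-dihydrobenzofuran-3-carboxylates, a cyclic case of the oxidative 1,2-aryl migration of aryl ketones to arylacetic esters. The five-membered ring O1–C2–C3–C3a–C7a is closed by contraction of the six-membered pyranone ring: the C3a–C3 bond forms by ipso attack of the arene on C3 through a bridged phenonium-type transition state as the C4–C4a bond breaks. C2 is untouched and stays R; C3 is set by substrate control, since the iodane enters trans to the C2 aryl group and is displaced with inversion, which places the ester trans to the aryl group (2R,3R). The step needs migration of C4a to win over migration of the electron-rich C2 aryl group, dehydrogenation and α-methoxylation; the trans-diequatorial conformer of 11 holds the C4–C4a bond antiperiplanar to the C3–I bond, the ring oxygen O1 ortho to C4a raises its migratory aptitude, and the bromine at C5 is only weakly deactivating.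

**Step 6**
Reactants: 12 methyl (2R,3R)-7-(benzyloxy)-2-[4-(benzyloxy)-3-methoxyphenyl]-4-bromo-2,3-dihydro-1-benzofuran-3-carboxylate
Product: 13 [(2R,3S)-7-(benzyloxy)-2-[4-(benzyloxy)-3-methoxyphenyl]-4-bromo-2,3-dihydro-1-benzofuran-3-yl]methanol
Conditions: LiAlH4, THF, 0 °C; aq. work-up
Reagents that add atoms: none
Why: Hydride reduction of the ester is fast at 0 °C, where the aryl bromide and benzyl ethers should be inert, and it avoids base-induced ring opening at C3, so both centres are kept (3R becomes 3S only through the change in substituent priority).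

**Step 7**
Reactants: 13 [(2R,3S)-7-(benzyloxy)-2-[4-(benzyloxy)-3-methoxyphenyl]-4-bromo-2,3-dihydro-1-benzofuran-3-yl]methanol
Product: 14 (2R,3S)-7-(benzyloxy)-2-[4-(benzyloxy)-3-methoxyphenyl]-3-[(benzyloxy)methyl]-4-bromo-2,3-dihydro-1-benzofuran
Conditions: NaH, BnBr, n-Bu4NI (cat.), DMF, 0 °C → rt
Reagents that add atoms: benzyl bromide, BrCc1ccccc1
Why: Williamson etherification masks the primary hydroxyl so that it cannot form a lactol with the later aldehyde or add to the enone, and the benzyl group is removed in the final hydrogenolysis.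

**Step 8**
Reactants: 14 (2R,3S)-7-(benzyloxy)-2-[4-(benzyloxy)-3-methoxyphenyl]-3-[(benzyloxy)methyl]-4-bromo-2,3-dihydro-1-benzofuran
Product: 16 (2R,3S)-7-(benzyloxy)-2-[4-(benzyloxy)-3-methoxyphenyl]-3-[(benzyloxy)methyl]-2,3-dihydro-1-benzofuran-4-carbaldehyde, via aryllithium 15 (not isolated)
Conditions: n-BuLi (1.1 equiv), THF, −78 °C; DMF, −78 → 0 °C; aq. NH4Cl
Reagents that add atoms: N,N-dimethylformamide, CN(C)C=O
Why: Bromine–lithium exchange at −78 °C should be much faster than deprotonation of the benzylic positions, and the aryllithium is formylated by DMF (Bouveault-type formylation).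

**Step 9**
Reactants: 17 1-(2,4,6-trihydroxyphenyl)ethan-1-one
Product: 18 1-[2,4-bis(benzyloxy)-6-hydroxyphenyl]ethan-1-one
Conditions: BnBr (2.1 equiv), K2CO3, DMF, rt → 50 °C
Reagents that add atoms: benzyl bromide, BrCc1ccccc1
Why: Selective Williamson etherification: two phenols are alkylated and one hydroxyl ortho to the acetyl group, hydrogen-bonded to it, should stay free.

**Step 10**
Reactants: 16 (2R,3S)-7-(benzyloxy)-2-[4-(benzyloxy)-3-methoxyphenyl]-3-[(benzyloxy)methyl]-2,3-dihydro-1-benzofuran-4-carbaldehyde; 18 1-[2,4-bis(benzyloxy)-6-hydroxyphenyl]ethan-1-one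
Product: 19 (E)-1-[2,4-bis(benzyloxy)-6-hydroxyphenyl]-3-[(2R,3S)-7-(benzyloxy)-2-[4-(benzyloxy)-3-methoxyphenyl]-3-[(benzyloxy)methyl]-2,3-dihydro-1-benzofuran-4-yl]prop-2-en-1-one
Conditions: KOH (aq.), EtOH/THF, rt
Reagents that add atoms: none
Why: Claisen–Schmidt condensation of the non-enolisable aldehyde with the acetophenone enolate should give the E-chalcone after dehydration, with no enolisable stereocentre in either partner.

**Step 11**
Reactants: 19 (E)-1-[2,4-bis(benzyloxy)-6-hydroxyphenyl]-3-[(2R,3S)-7-(benzyloxy)-2-[4-(benzyloxy)-3-methoxyphenyl]-3-[(benzyloxy)methyl]-2,3-dihydro-1-benzofuran-4-yl]prop-2-en-1-one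
Product: 21 5,7-bis(benzyloxy)-2-[(2R,3S)-7-(benzyloxy)-2-[4-(benzyloxy)-3-methoxyphenyl]-3-[(benzyloxy)methyl]-2,3-dihydro-1-benzofuran-4-yl]-3-hydroxy-4H-chromen-4-one, via dihydroflavonol 20 (not isolated)
Conditions: 30% H2O2, NaOH (aq.), MeOH/THF, 0 °C → rt
Reagents that add atoms: hydrogen peroxide, OO
Why: Algar–Flynn–Oyamada reaction: alkaline hydrogen peroxide oxidises the 2'-hydroxychalcone with 6-endo closure of the phenoxide to the dihydroflavonol, which is dehydrogenated in the same pot to the flavonol, so the transient centres of 20 are lost.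

**Step 12**
Reactants: 21 5,7-bis(benzyloxy)-2-[(2R,3S)-7-(benzyloxy)-2-[4-(benzyloxy)-3-methoxyphenyl]-3-[(benzyloxy)methyl]-2,3-dihydro-1-benzofuran-4-yl]-3-hydroxy-4H-chromen-4-one
Product: 22 3,5,7-trihydroxy-2-[(2R,3S)-7-hydroxy-2-(4-hydroxy-3-methoxyphenyl)-3-(hydroxymethyl)-2,3-dihydro-1-benzofuran-4-yl]-4H-chromen-4-one
Conditions: H2 (1 atm), Pd(OH)2 on carbon, THF/MeOH, rt
Reagents that add atoms: none
Why: Catalytic hydrogenolysis should cleave the four aryl benzyl ethers and the alkyl benzyl ether, while the flavonol double bond, the aryl methyl ether and the cyclic benzylic ether are expected to survive at ambient pressure.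

**Compound list**
1 | 1,2-bis(benzyloxy)-4-bromobenzene | Brc1ccc(OCc2ccccc2)c(OCc2ccccc2)c1 | starting material
2 | [2,3-bis(benzyloxy)-6-bromophenyl]lithium | [Li]c1c(Br)ccc(OCc2ccccc2)c1OCc1ccccc1 | intermediate
3 | 1-[2,3-bis(benzyloxy)-6-bromophenyl]ethan-1-one | CC(=O)c1c(Br)ccc(OCc2ccccc2)c1OCc1ccccc1 | intermediate
4 | 1-[3-(benzyloxy)-6-bromo-2-hydroxyphenyl]ethan-1-one | CC(=O)c1c(Br)ccc(OCc2ccccc2)c1O | intermediate
5 | (E)-1-[3-(benzyloxy)-6-bromo-2-hydroxyphenyl]-3-(dimethylamino)prop-2-en-1-one | CN(C)/C=C/C(=O)c1c(Br)ccc(OCc2ccccc2)c1O | intermediate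
6 | 8-(benzyloxy)-5-bromo-4H-chromen-4-one | O=c1ccoc2c(OCc3ccccc3)ccc(Br)c12 | intermediate
7 | [4-(benzyloxy)-3-methoxyphenyl]boronic acid | COc1cc(B(O)O)ccc1OCc1ccccc1 | starting material
8 | (2R)-8-(benzyloxy)-2-[4-(benzyloxy)-3-methoxyphenyl]-5-bromo-2,3-dihydro-4H-chromen-4-one | COc1cc([C@@H]2Oc3c(OCc4ccccc4)ccc(Br)c3C(=O)C2)ccc1OCc1ccccc1 | intermediate
9 | (2R)-8-(benzyloxy)-2-[4-(benzyloxy)-3-methoxyphenyl]-5-bromo-4,4-dimethoxy-3,4-dihydro-2H-chromene | COc1cc([C@@H]2Oc3c(OCc4ccccc4)ccc(Br)c3C(OC)(OC)C2)ccc1OCc1ccccc1 | intermediate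
10 | (2R)-8-(benzyloxy)-2-[4-(benzyloxy)-3-methoxyphenyl]-5-bromo-4-methoxy-2H-chromene | COc1cc([C@@H]2Oc3c(OCc4ccccc4)ccc(Br)c3C(OC)=C2)ccc1OCc1ccccc1 | intermediate
11 | (acetyloxy)[(2S,3S)-8-(benzyloxy)-2-[4-(benzyloxy)-3-methoxyphenyl]-5-bromo-4,4-dimethoxy-3,4-dihydro-2H-chromen-3-yl](phenyl)-λ3-iodane (2,3-trans; C2 arranged as in 8, its descriptor changes only through substituent priority) | COc1cc([C@@H]2Oc3c(OCc4ccccc4)ccc(Br)c3C(OC)(OC)[C@H]2I(OC(C)=O)c2ccccc2)ccc1OCc1ccccc1 | intermediate
12 | methyl (2R,3R)-7-(benzyloxy)-2-[4-(benzyloxy)-3-methoxyphenyl]-4-bromo-2,3-dihydro-1-benzofuran-3-carboxylate (trans) | COc1cc([C@@H]2Oc3c(OCc4ccccc4)ccc(Br)c3[C@H]2C(=O)OC)ccc1OCc1ccccc1 | intermediate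
13 | [(2R,3S)-7-(benzyloxy)-2-[4-(benzyloxy)-3-methoxyphenyl]-4-bromo-2,3-dihydro-1-benzofuran-3-yl]methanol | COc1cc([C@@H]2Oc3c(OCc4ccccc4)ccc(Br)c3[C@H]2CO)ccc1OCc1ccccc1 | intermediate
14 | (2R,3S)-7-(benzyloxy)-2-[4-(benzyloxy)-3-methoxyphenyl]-3-[(benzyloxy)methyl]-4-bromo-2,3-dihydro-1-benzofuran | COc1cc([C@@H]2Oc3c(OCc4ccccc4)ccc(Br)c3[C@H]2COCc2ccccc2)ccc1OCc1ccccc1 | intermediate
15 | [(2R,3S)-7-(benzyloxy)-2-[4-(benzyloxy)-3-methoxyphenyl]-3-[(benzyloxy)methyl]-2,3-dihydro-1-benzofuran-4-yl]lithium | COc1cc([C@@H]2Oc3c(OCc4ccccc4)ccc([Li])c3[C@H]2COCc2ccccc2)ccc1OCc1ccccc1 | intermediate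
16 | (2R,3S)-7-(benzyloxy)-2-[4-(benzyloxy)-3-methoxyphenyl]-3-[(benzyloxy)methyl]-2,3-dihydro-1-benzofuran-4-carbaldehyde | COc1cc([C@@H]2Oc3c(OCc4ccccc4)ccc(C=O)c3[C@H]2COCc2ccccc2)ccc1OCc1ccccc1 | intermediate
17 | 1-(2,4,6-trihydroxyphenyl)ethan-1-one | CC(=O)c1c(O)cc(O)cc1O | starting material
18 | 1-[2,4-bis(benzyloxy)-6-hydroxyphenyl]ethan-1-one | CC(=O)c1c(O)cc(OCc2ccccc2)cc1OCc1ccccc1 | intermediate
19 | (E)-1-[2,4-bis(benzyloxy)-6-hydroxyphenyl]-3-[(2R,3S)-7-(benzyloxy)-2-[4-(benzyloxy)-3-methoxyphenyl]-3-[(benzyloxy)methyl]-2,3-dihydro-1-benzofuran-4-yl]prop-2-en-1-one | COc1cc([C@@H]2Oc3c(OCc4ccccc4)ccc(/C=C/C(=O)c4c(O)cc(OCc5ccccc5)cc4OCc4ccccc4)c3[C@H]2COCc2ccccc2)ccc1OCc1ccccc1 | intermediate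
20 | 5,7-bis(benzyloxy)-2-[(2R,3S)-7-(benzyloxy)-2-[4-(benzyloxy)-3-methoxyphenyl]-3-[(benzyloxy)methyl]-2,3-dihydro-1-benzofuran-4-yl]-3-hydroxy-2,3-dihydro-4H-chromen-4-one (trans-dihydroflavonol; both diastereomers at the two transient chromanone centres, left undefined in the SMILES) | COc1cc([C@@H]2Oc3c(OCc4ccccc4)ccc(C4Oc5cc(OCc6ccccc6)cc(OCc6ccccc6)c5C(=O)C4O)c3[C@H]2COCc2ccccc2)ccc1OCc1ccccc1 | intermediate
21 | 5,7-bis(benzyloxy)-2-[(2R,3S)-7-(benzyloxy)-2-[4-(benzyloxy)-3-methoxyphenyl]-3-[(benzyloxy)methyl]-2,3-dihydro-1-benzofuran-4-yl]-3-hydroxy-4H-chromen-4-one | COc1cc([C@@H]2Oc3c(OCc4ccccc4)ccc(-c4oc5cc(OCc6ccccc6)cc(OCc6ccccc6)c5c(=O)c4O)c3[C@H]2COCc2ccccc2)ccc1OCc1ccccc1 | intermediate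
22 | 3,5,7-trihydroxy-2-[(2R,3S)-7-hydroxy-2-(4-hydroxy-3-methoxyphenyl)-3-(hydroxymethyl)-2,3-dihydro-1-benzofuran-4-yl]-4H-chromen-4-one | COc1cc([C@@H]2Oc3c(O)ccc(-c4oc5cc(O)cc(O)c5c(=O)c4O)c3[C@H]2CO)ccc1O | target

**Step count and risks**
Total: 12 steps. Longest linear sequence: 11 steps (steps 1–8 and 10–12; step 9 is a one-step side branch).

Steps most likely to fail:

Step 5. The aryl shift may lose to migration of the electron-rich C2 aryl group, to dehydrogenation or to α-methoxylation; ketalisation next to the peri bromine may be slow; and the dialkoxyphenyl ring may be attacked by the iodine reagent. The fallback sets out from 8 and comes back at 12, and makes the same bond by a carbene-type ring contraction. The lithium enolate of 8 (LiN(SiMe3)2, THF, −78 °C) would be acylated with CF3CO2CH2CF3 to the 3-trifluoroacetyl flavanone (enol form) F1. Detrifluoroacetylative diazo transfer (MsN3, Et3N, aqueous MeCN) would give the 3-diazoflavanone F2. Irradiation at 365 nm in MeOH should trigger a Wolff rearrangement in which C4a migrates to C3 with loss of nitrogen; methanol traps the ketene to give 12 together with the cis ester F3, which catalytic DBU (CH2Cl2, 0 °C) should equilibrate to trans ester 12.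

Step 11. Ring closure may go 5-exo (aurone pathway) instead of 6-endo, a known tendency when the ketone ring carries a 6'-alkoxy group and the aldehyde-derived ring is ortho-substituted. The fallback sets out from 19 and comes back at 21, separating cyclisation from hydroxylation. Oxidative cyclisation with catalytic I2 in DMSO at 120 °C would give the flavone F4. Epoxidation of its C2=C3 bond with dimethyldioxirane (acetone/CH2Cl2, 0 °C) would give the 2,3-epoxyflavanone F5, which catalytic p-TsOH should open and tautomerise to flavonol 21.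

Step 4. Conjugate arylation may suffer from protodeboronation of the electron-rich boronic acid, slow insertion next to the 5-bromo group, or insufficient facial discrimination. The fallback sets out from 4 and comes back at 8, setting C2 by C–O instead of C–C bond formation. Claisen–Schmidt condensation of 4 with 4-(benzyloxy)-3-methoxybenzaldehyde (KOH, EtOH, 0 °C, cold acidic quench) would give the 2'-hydroxychalcone F6. Enantioselective intramolecular oxa-Michael addition under a cinchona-derived bifunctional thiourea (toluene, rt; the pseudo-enantiomer that gives the 2R series) should then give 8.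

**Further compounds**
F1 | step 5 | 1-[(2S)-8-(benzyloxy)-2-[4-(benzyloxy)-3-methoxyphenyl]-5-bromo-4-hydroxy-2H-chromen-3-yl]-2,2,2-trifluoroethan-1-one (enol form of the 3-trifluoroacetyl flavanone; C2 arranged as in 8, descriptor changed by priority only) | COc1cc([C@@H]2Oc3c(OCc4ccccc4)ccc(Br)c3C(O)=C2C(=O)C(F)(F)F)ccc1OCc1ccccc1
F2 | step 5 | (2S)-8-(benzyloxy)-2-[4-(benzyloxy)-3-methoxyphenyl]-5-bromo-3-diazo-2,3-dihydro-4H-chromen-4-one (C2 arranged as in 8, descriptor changed by priority only) | COc1cc([C@@H]2Oc3c(OCc4ccccc4)ccc(Br)c3C(=O)C2=[N+]=[N-])ccc1OCc1ccccc1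
F3 | step 5 | methyl (2R,3S)-7-(benzyloxy)-2-[4-(benzyloxy)-3-methoxyphenyl]-4-bromo-2,3-dihydro-1-benzofuran-3-carboxylate (cis) | COc1cc([C@@H]2Oc3c(OCc4ccccc4)ccc(Br)c3[C@@H]2C(=O)OC)ccc1OCc1ccccc1
F4 | step 11 | 5,7-bis(benzyloxy)-2-[(2R,3S)-7-(benzyloxy)-2-[4-(benzyloxy)-3-methoxyphenyl]-3-[(benzyloxy)methyl]-2,3-dihydro-1-benzofuran-4-yl]-4H-chromen-4-one | COc1cc([C@@H]2Oc3c(OCc4ccccc4)ccc(-c4cc(=O)c5c(OCc6ccccc6)cc(OCc6ccccc6)cc5o4)c3[C@H]2COCc2ccccc2)ccc1OCc1ccccc1
F5 | step 11 | 2,3-epoxide of F4: 5,7-bis(benzyloxy)-2-[(2R,3S)-7-(benzyloxy)-2-[4-(benzyloxy)-3-methoxyphenyl]-3-[(benzyloxy)methyl]-2,3-dihydro-1-benzofuran-4-yl]-2,3-epoxy-2,3-dihydro-4H-chromen-4-one (both epoxide diastereomers, epoxide centres left undefined) | COc1cc([C@@H]2Oc3c(OCc4ccccc4)ccc(C45OC4C(=O)c4c(OCc6ccccc6)cc(OCc6ccccc6)cc4O5)c3[C@H]2COCc2ccccc2)ccc1OCc1ccccc1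
F6 | step 4 | (E)-1-[3-(benzyloxy)-6-bromo-2-hydroxyphenyl]-3-[4-(benzyloxy)-3-methoxyphenyl]prop-2-en-1-one | COc1cc(/C=C/C(=O)c2c(Br)ccc(OCc3ccccc3)c2O)ccc1OCc1ccccc1
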